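**Retrosynthetic overview**

1. Last cut: the methylcyclohexene ring (ring D) is opened by an intermolecular exo Diels–Alder disconnection into the (E)-dehydroprenyl diene on ring B of a (2R,3R)-dihydroflavonol and (E)-2,2',4,4'-tetrahydroxychalcone; this step sets the three cyclohexene stereocentres.
2. Key cut: ring C at O1–C2 and C4–C4a; both bonds come from one [3+3] annulation of an O,C-dilithiated resorcinol (ring A) with a (2R,3S)-α,β-epoxy morpholine amide that already carries ring B and the diene.
3. Enabling feature: ring A is a resorcinol in which C4a is ortho to O1 and para to the C7 oxygen, so O1 and C4a can be delivered together as a 2-lithiophenoxide made from 4-bromoresorcinol. C2 is benzylic to ring B, whose C2' and C4' oxygens steer phenoxide opening of the epoxide to C2 (6-endo, inversion) and so turn the epoxide configuration into the trans-(2R,3R) ketol.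
4. Remaining cuts: the epoxide by catalytic asymmetric epoxidation of an (E)-enamide (Horner–Wadsworth–Emmons from the aldehyde); the diene by Suzuki–Miyaura coupling at C3' of 2,4-dihydroxy-3-iodobenzaldehyde.
5. Order of ring formation: rings A and B are bought as arenes, ring C is formed in step 8, ring D in step 10.

Key step: step 8

Remark (assumption on the chemistry): the samarium/(S)-BINOL catalyst of step 6 is taken to deliver the (2R,3S)-epoxide (should the opposite sense be found, (R)-BINOL is used); the morpholine phosphonate of step 5 and the tetrahydroxychalcone of step 10 are taken as catalogue chemicals.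

**Route**

Step 1
Reactants: 1 2,4-dihydroxybenzaldehyde
Product: 2 2,4-dihydroxy-3-iodobenzaldehyde
Conditions: I2, HIO3, EtOH/H2O, 35 °C
Reagents that add atoms: iodine [I][I]; iodic acid OI(=O)=O
Why: Electrophilic aromatic iodination, in which the carbon between the two hydroxyl groups is the most activated position and HIO3 reoxidises the iodide formed so that the iodination is not reversed.

Step 2
Reactants: 2 2,4-dihydroxy-3-iodobenzaldehyde
Product: 3 2,4-bis(tert-butyldimethylsilyloxy)-3-iodobenzaldehyde
Conditions: t-BuMe2SiCl, imidazole, DMAP (cat.), DMF, rt to 40 °C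
Reagents that add atoms: tert-butyldimethylsilyl chloride CC(C)(C)[Si](C)(C)Cl
Why: Silylation of both phenols (nucleophilic catalysis by imidazole/DMAP) removes the acidic protons that would quench the phosphonate anion, the lanthanide catalyst and the aryllithium of later steps, and the silyl ethers can be removed at the end with buffered fluoride under conditions that the diene and the ketol tolerate.

Step 3
Reactants: 4 2-methylbut-1-en-3-yne; 5 pinacolborane
Product: 6 (E)-4,4,5,5-tetramethyl-2-(3-methylbuta-1,3-dien-1-yl)-1,3,2-dioxaborolane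
Conditions: Cp2Zr(H)Cl (5 mol%), Et3N (10 mol%), neat, 60 °C
Reagents that add atoms: none
Why: Zirconium-catalysed hydroboration of a terminal alkyne, a syn anti-Markovnikov addition that gives the (E)-alkenylboronate and leaves the 1,1-disubstituted alkene untouched.

Step 4
Reactants: 3 2,4-bis(tert-butyldimethylsilyloxy)-3-iodobenzaldehyde; 6 (E)-4,4,5,5-tetramethyl-2-(3-methylbuta-1,3-dien-1-yl)-1,3,2-dioxaborolane
Product: 7 2,4-bis(tert-butyldimethylsilyloxy)-3-[(E)-3-methylbuta-1,3-dien-1-yl]benzaldehyde
Conditions: Pd(OAc)2 (5 mol%), SPhos (10 mol%), K3PO4, toluene/H2O (20:1), 50 °C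
Reagents that add atoms: none
Why: Suzuki–Miyaura cross-coupling with retention of the (E)-alkenyl geometry; the bulky electron-rich SPhos ligand is chosen for the iodide flanked by two silyloxy groups and the weakly basic biphasic medium is meant to spare the aryl silyl ethers and the aldehyde.

Step 5
Reactants: 7 2,4-bis(tert-butyldimethylsilyloxy)-3-[(E)-3-methylbuta-1,3-dien-1-yl]benzaldehyde; 8 diethyl [2-(morpholin-4-yl)-2-oxoethyl]phosphonate
Product: 9 (E)-3-{2,4-bis(tert-butyldimethylsilyloxy)-3-[(E)-3-methylbuta-1,3-dien-1-yl]phenyl}-1-(morpholin-4-yl)prop-2-en-1-one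
Conditions: NaH, THF, 0 °C to rt
Reagents that add atoms: none
Why: Horner–Wadsworth–Emmons olefination with an amide-stabilised phosphonate anion, which gives the (E)-enamide through the thermodynamically favoured anti oxaphosphetane and installs the morpholine amide that later serves as the acyl donor.

Step 6
Reactants: 9 (E)-3-{2,4-bis(tert-butyldimethylsilyloxy)-3-[(E)-3-methylbuta-1,3-dien-1-yl]phenyl}-1-(morpholin-4-yl)prop-2-en-1-one
Product: 10 {(2R,3S)-3-[2,4-bis(tert-butyldimethylsilyloxy)-3-((E)-3-methylbuta-1,3-dien-1-yl)phenyl]oxiran-2-yl}(morpholin-4-yl)methanone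
Conditions: Sm(O-iPr)3 (10 mol%), (S)-BINOL (10 mol%), Ph3As=O (10 mol%), t-BuOOH (in decane), 4 Å MS, THF, rt
Reagents that add atoms: tert-butyl hydroperoxide CC(C)(C)OO
Why: Lanthanide–BINOL-catalysed nucleophilic (Weitz–Scheffer-type) asymmetric epoxidation of an α,β-unsaturated morpholine amide: the samarium-bound peroxide adds in conjugate fashion only to the electron-poor enamide double bond, so the electron-rich diene is untouched, the (E)-geometry gives the trans epoxide and the chiral ligand selects the face that sets both epoxide centres as (2R,3S).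

Step 7
Reactants: 11 4-bromoresorcinol
Product: 12 2-bromo-5-(triisopropylsilyloxy)phenol
Conditions: i-Pr3SiCl (1.0 equiv), imidazole, CH2Cl2/DMF, −20 to 0 °C
Reagents that add atoms: triisopropylsilyl chloride CC(C)[Si](Cl)(C(C)C)C(C)C
Why: Regioselective mono-silylation of a diol: the bulky silyl chloride should react at the unhindered hydroxyl para to bromine and leave the shielded hydroxyl ortho to bromine (the future O1) free.

Step 8
Reactants: 12 2-bromo-5-(triisopropylsilyloxy)phenol; 10 {(2R,3S)-3-[2,4-bis(tert-butyldimethylsilyloxy)-3-((E)-3-methylbuta-1,3-dien-1-yl)phenyl]oxiran-2-yl}(morpholin-4-yl)methanone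
Product: 16 (2R,3R)-2-{2,4-bis(tert-butyldimethylsilyloxy)-3-[(E)-3-methylbuta-1,3-dien-1-yl]phenyl}-3-hydroxy-7-(triisopropylsilyloxy)chroman-4-one, via lithium 2-lithio-5-(triisopropylsilyloxy)phenoxide 13 (not isolated), via dilithium salt of the tetrahedral morpholine adduct 14 (not isolated), via 2-hydroxyaryl (2R,3S)-epoxy ketone 15 (not isolated)
Conditions: 12 (1.2 equiv), n-BuLi (2.4 equiv), THF, −78 to 0 °C; then 10, −78 to −30 °C; then AcOH, MeOH, −30 °C to rt
Reagents that add atoms: none
Why: Deprotonation and bromine–lithium exchange turn 12 into the O,C-dilithio species 13, whose aryl carbanion (the future C4a) adds to the morpholine amide of 10 to give the stable tetrahedral adduct 14; the acetic acid quench collapses 14 to the 2-hydroxyaryl epoxy ketone 15, whose phenol (the future O1) then opens the epoxide at the benzylic carbon to give 16. The closest known reaction types are the ketone synthesis from α,β-epoxy morpholine (Weinreb-type) amides with organolithiums and the cyclisation of 2'-hydroxychalcone epoxides to trans-dihydroflavonols (the ring-forming half of the Algar–Flynn–Oyamada reaction). Ring C closes in the 6-endo-tet mode on the epoxide. C2 is set by inversion at the benzylic epoxide carbon (3S in 10 becomes 2R) and C3 is the untouched α-carbon of the epoxide (2R becomes 3R), so the trans-(2R,3R) ketol is both the stereospecific and the thermodynamically preferred diequatorial product. The step needs a single C-acylation before any epoxide opening and 6-endo instead of 5-exo closure: the first is secured by the chelated adduct 14, which does not release a ketone until the quench, the second by ring B, whose C2' and C4' silyloxy groups stabilise positive charge at C2 while the carbonyl group destabilises it at C3.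

Step 9
Reactants: 16 (2R,3R)-2-{2,4-bis(tert-butyldimethylsilyloxy)-3-[(E)-3-methylbuta-1,3-dien-1-yl]phenyl}-3-hydroxy-7-(triisopropylsilyloxy)chroman-4-one
Product: 17 (2R,3R)-2-{2,4-dihydroxy-3-[(E)-3-methylbuta-1,3-dien-1-yl]phenyl}-3,7-dihydroxychroman-4-one
Conditions: n-Bu4NF/AcOH (1:1, 3.3 equiv), THF, 0 °C; product used at once
Reagents that add atoms: none
Why: Fluoride-mediated cleavage of the three aryl silyl ethers, buffered with acetic acid so that neither the base-sensitive ketol (C2/C3) nor the acid-sensitive 2-hydroxyaryl diene meets strong base or acid, and no stereocentre is touched.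

Step 10
Reactants: 17 (2R,3R)-2-{2,4-dihydroxy-3-[(E)-3-methylbuta-1,3-dien-1-yl]phenyl}-3,7-dihydroxychroman-4-one; 18 (E)-1,3-bis(2,4-dihydroxyphenyl)prop-2-en-1-one
Product: 19 guangsangon K
Conditions: exo-selective FAD-dependent intermolecular Diels–Alderase of the Morus alba MaDA family (MaDA-3 type, recombinant), Tris-HCl buffer pH 8.0, 5% DMSO, 37 °C
Reagents that add atoms: none
Why: Enzyme-catalysed intermolecular Diels–Alder reaction: the Diels–Alderase should bind the chelated 2'-hydroxychalcone dienophile and the dehydroprenyl diene flanked by two phenolic hydroxyls (the substitution pattern of its native substrates) in an exo transition state and so set the three cyclohexene stereocentres (1R,5S,6R; all-trans) under enzyme control with the regiochemistry of the natural adducts (diene CH2 terminus to the chalcone β-carbon), while C2 and C3 are spectators and the 2,3-trans ketol is the preferred ring C configuration at pH 8.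

**Compound list**

1 | 2,4-dihydroxybenzaldehyde | O=Cc1ccc(O)cc1O | starting material
2 | 2,4-dihydroxy-3-iodobenzaldehyde | Oc1ccc(C=O)c(O)c1I | intermediate
3 | 2,4-bis(tert-butyldimethylsilyloxy)-3-iodobenzaldehyde | CC(C)(C)[Si](C)(C)Oc1ccc(C=O)c(O[Si](C)(C)C(C)(C)C)c1I | intermediate
4 | 2-methylbut-1-en-3-yne | C=C(C)C#C | starting material
5 | pinacolborane (4,4,5,5-tetramethyl-1,3,2-dioxaborolane) | B1OC(C)(C)C(C)(C)O1 | starting material
6 | (E)-4,4,5,5-tetramethyl-2-(3-methylbuta-1,3-dien-1-yl)-1,3,2-dioxaborolane | CC(=C)/C=C/B1OC(C)(C)C(C)(C)O1 | intermediate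
7 | 2,4-bis(tert-butyldimethylsilyloxy)-3-[(E)-3-methylbuta-1,3-dien-1-yl]benzaldehyde | CC(=C)/C=C/c1c(O[Si](C)(C)C(C)(C)C)ccc(C=O)c1O[Si](C)(C)C(C)(C)C | intermediate
8 | diethyl [2-(morpholin-4-yl)-2-oxoethyl]phosphonate | CCOP(=O)(CC(=O)N1CCOCC1)OCC | starting material
9 | (E)-3-{2,4-bis(tert-butyldimethylsilyloxy)-3-[(E)-3-methylbuta-1,3-dien-1-yl]phenyl}-1-(morpholin-4-yl)prop-2-en-1-one | CC(=C)/C=C/c1c(O[Si](C)(C)C(C)(C)C)ccc(/C=C/C(=O)N2CCOCC2)c1O[Si](C)(C)C(C)(C)C | intermediate
10 | {(2R,3S)-3-[2,4-bis(tert-butyldimethylsilyloxy)-3-((E)-3-methylbuta-1,3-dien-1-yl)phenyl]oxiran-2-yl}(morpholin-4-yl)methanone | O=C([C@@H]1O[C@H]1c1ccc(O[Si](C)(C)C(C)(C)C)c(/C=C/C(C)=C)c1O[Si](C)(C)C(C)(C)C)N1CCOCC1 | intermediate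
11 | 4-bromoresorcinol (4-bromobenzene-1,3-diol) | Oc1ccc(Br)c(O)c1 | starting material
12 | 2-bromo-5-(triisopropylsilyloxy)phenol | Oc1cc(O[Si](C(C)C)(C(C)C)C(C)C)ccc1Br | intermediate
13 | lithium 2-lithio-5-(triisopropylsilyloxy)phenoxide | [Li]Oc1cc(O[Si](C(C)C)(C(C)C)C(C)C)ccc1[Li] | intermediate (not isolated)
14 | dilithium {(2R,3S)-3-[2,4-bis(tert-butyldimethylsilyloxy)-3-((E)-3-methylbuta-1,3-dien-1-yl)phenyl]oxiran-2-yl}(morpholin-4-yl)[2-oxido-4-(triisopropylsilyloxy)phenyl]methanolate | [Li]OC(N1CCOCC1)([C@@H]1O[C@H]1c1ccc(O[Si](C)(C)C(C)(C)C)c(/C=C/C(C)=C)c1O[Si](C)(C)C(C)(C)C)c1ccc(O[Si](C(C)C)(C(C)C)C(C)C)cc1O[Li] | intermediate (not isolated)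
15 | {(2R,3S)-3-[2,4-bis(tert-butyldimethylsilyloxy)-3-((E)-3-methylbuta-1,3-dien-1-yl)phenyl]oxiran-2-yl}[2-hydroxy-4-(triisopropylsilyloxy)phenyl]methanone | O=C([C@@H]1O[C@H]1c1ccc(O[Si](C)(C)C(C)(C)C)c(/C=C/C(C)=C)c1O[Si](C)(C)C(C)(C)C)c1ccc(O[Si](C(C)C)(C(C)C)C(C)C)cc1O | intermediate (not isolated)
16 | (2R,3R)-2-{2,4-bis(tert-butyldimethylsilyloxy)-3-[(E)-3-methylbuta-1,3-dien-1-yl]phenyl}-3-hydroxy-7-(triisopropylsilyloxy)chroman-4-one | CC(=C)/C=C/c1c(O[Si](C)(C)C(C)(C)C)ccc([C@H]2Oc3cc(O[Si](C(C)C)(C(C)C)C(C)C)ccc3C(=O)[C@@H]2O)c1O[Si](C)(C)C(C)(C)C | intermediate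
17 | (2R,3R)-2-{2,4-dihydroxy-3-[(E)-3-methylbuta-1,3-dien-1-yl]phenyl}-3,7-dihydroxychroman-4-one | CC(=C)/C=C/c1c(O)ccc([C@H]2Oc3cc(O)ccc3C(=O)[C@@H]2O)c1O | intermediate
18 | (E)-1,3-bis(2,4-dihydroxyphenyl)prop-2-en-1-one (2,2',4,4'-tetrahydroxychalcone) | O=C(/C=C/c1ccc(O)cc1O)c1ccc(O)cc1O | starting material
19 | guangsangon K: (2R,3R)-2-{3-[(1R,5S,6R)-6-(2,4-dihydroxybenzoyl)-5-(2,4-dihydroxyphenyl)-3-methylcyclohex-2-en-1-yl]-2,4-dihydroxyphenyl}-3,7-dihydroxychroman-4-one | CC1=C[C@@H](c2c(O)ccc([C@H]3Oc4cc(O)ccc4C(=O)[C@@H]3O)c2O)[C@H](C(=O)c2ccc(O)cc2O)[C@@H](c2ccc(O)cc2O)C1 | target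

**Step count and risks**

Total step count: 10. Longest linear sequence: 8 steps (steps 1, 2, 4, 5, 6, 8, 9, 10, from compound 1).

Steps most likely to fail:

Step 8 (key annulation). What may go wrong: the dianion may add twice or attack the epoxide instead of the amide, or the freed phenol may close at the α-carbon (5-exo) or through an ionised benzylic centre with loss of the trans relationship. Fallback (stepwise, with a protected phenol and an isolated ketone): setting out from 12, O-allylation (allyl bromide, K2CO3, acetone) should give 2-(allyloxy)-1-bromo-4-(triisopropylsilyloxy)benzene F1. Bromine–lithium exchange (n-BuLi, THF, −78 °C) and addition to 10 should give the isolable [2-(allyloxy)-4-(triisopropylsilyloxy)phenyl]{(2R,3S)-3-[2,4-bis(tert-butyldimethylsilyloxy)-3-((E)-3-methylbuta-1,3-dien-1-yl)phenyl]oxiran-2-yl}methanone F2. Neutral Tsuji–Trost-type deallylation (Pd(PPh3)4, morpholine, THF, rt) then releases the phenol 15, whose ring closure can be tuned on its own (NaOAc/AcOH in MeOH, or silica gel), and the sequence comes back to the route at 16.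

Step 10 (enzymatic Diels–Alder reaction). What may go wrong: the enzyme may not turn over this diene/dienophile pair or may lose its exo preference, or the free 2-hydroxyaryl diene may cyclise to a chromene or polymerise faster than it is captured. Fallback (chiral boron Lewis acid on protected partners): setting out from 16, desilylation as in step 9 followed in the same flask by Ac2O/pyridine/DMAP should give (2R,3R)-3,7-diacetoxy-2-{2,4-diacetoxy-3-[(E)-3-methylbuta-1,3-dien-1-yl]phenyl}chroman-4-one F3. Compound 18 is converted with Ac2O (3 equiv)/pyridine at 0 °C into (E)-1-(4-acetoxy-2-hydroxyphenyl)-3-(2,4-diacetoxyphenyl)prop-2-en-1-one F4, in which the chelated 2'-hydroxyl stays free. The Diels–Alder reaction of F3 with F4 is promoted by a stoichiometric chiral borate made from VANOL, BH3·THF and AcOH (the ligand enantiomer that gives the (1R,5S,6R) cyclohexene; PhCF3, rt to 40 °C) and should give, after chromatographic separation from the endo isomer, the exo adduct heptaacetate of guangsangon K F5. Transesterification (K2CO3, degassed MeOH, 0 °C, then AcOH) removes the seven acetates and comes back to the route at 19.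

Step 6 (asymmetric epoxidation). What may go wrong: slow or poorly face-selective peroxide addition to the hindered, electron-rich enamide, or loss of aryl silyl ethers to the basic lanthanide alkoxide. Fallback (electrophilic organocatalytic epoxidation before the diene is present): setting out from 3, Horner–Wadsworth–Emmons reaction with 8 (NaH, THF) should give (E)-3-[2,4-bis(tert-butyldimethylsilyloxy)-3-iodophenyl]-1-(morpholin-4-yl)prop-2-en-1-one F6. Shi epoxidation with the enantiomeric (L-fructose-derived) ketone catalyst (Oxone (2KHSO5·KHSO4·K2SO4), K2CO3 buffer, MeCN/dimethoxymethane/H2O, 0 °C), possible here because no diene is yet in the molecule, should give {(2R,3S)-3-[2,4-bis(tert-butyldimethylsilyloxy)-3-iodophenyl]oxiran-2-yl}(morpholin-4-yl)methanone F7. Suzuki–Miyaura coupling of F7 with 6 under the conditions of step 4 comes back to the route at 10.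

Further compounds
F1 | step 8 | 2-(allyloxy)-1-bromo-4-(triisopropylsilyloxy)benzene | C=CCOc1cc(O[Si](C(C)C)(C(C)C)C(C)C)ccc1Br
F2 | step 8 | [2-(allyloxy)-4-(triisopropylsilyloxy)phenyl]{(2R,3S)-3-[2,4-bis(tert-butyldimethylsilyloxy)-3-((E)-3-methylbuta-1,3-dien-1-yl)phenyl]oxiran-2-yl}methanone | O=C([C@@H]1O[C@H]1c1ccc(O[Si](C)(C)C(C)(C)C)c(/C=C/C(C)=C)c1O[Si](C)(C)C(C)(C)C)c1ccc(O[Si](C(C)C)(C(C)C)C(C)C)cc1OCC=C
F3 | step 10 | (2R,3R)-3,7-diacetoxy-2-{2,4-diacetoxy-3-[(E)-3-methylbuta-1,3-dien-1-yl]phenyl}chroman-4-one | CC(=C)/C=C/c1c(OC(C)=O)ccc([C@H]2Oc3cc(OC(C)=O)ccc3C(=O)[C@@H]2OC(C)=O)c1OC(C)=O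
F4 | step 10 | (E)-1-(4-acetoxy-2-hydroxyphenyl)-3-(2,4-diacetoxyphenyl)prop-2-en-1-one | O=C(/C=C/c1ccc(OC(C)=O)cc1OC(C)=O)c1ccc(OC(C)=O)cc1O
F5 | step 10 | exo adduct heptaacetate of guangsangon K (all phenols except the ketone-chelated one and the 3-hydroxyl acetylated) | CC1=C[C@@H](c2c(OC(C)=O)ccc([C@H]3Oc4cc(OC(C)=O)ccc4C(=O)[C@@H]3OC(C)=O)c2OC(C)=O)[C@H](C(=O)c2ccc(OC(C)=O)cc2O)[C@@H](c2ccc(OC(C)=O)cc2OC(C)=O)C1
F6 | step 6 | (E)-3-[2,4-bis(tert-butyldimethylsilyloxy)-3-iodophenyl]-1-(morpholin-4-yl)prop-2-en-1-one | CC(C)(C)[Si](C)(C)Oc1ccc(/C=C/C(=O)N2CCOCC2)c(O[Si](C)(C)C(C)(C)C)c1I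
F7 | step 6 | {(2R,3S)-3-[2,4-bis(tert-butyldimethylsilyloxy)-3-iodophenyl]oxiran-2-yl}(morpholin-4-yl)methanone | O=C([C@@H]1O[C@H]1c1ccc(O[Si](C)(C)C(C)(C)C)c(c1O[Si](C)(C)C(C)(C)C)I)N1CCOCC1
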